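**Retrosynthetic overview**
- The side chain is cut at C2'–C3': a visible-light nickel/iridium doubly decarboxylative coupling joins a phthalide propanoic acid (as its N-acyloxyphthalimide) with (12S)-12-hydroxy-9-oxotridecanoic acid.
- The keto acid comes from (S)-γ-valerolactone, which brings the carbinol stereocentre, by C-acylation with methyl 9-chloro-9-oxononanoate and decarboxylative hydrolysis.
- The phthalide acid comes from an acetylenic ester that carries the γ-butyrolactone stereocentre, by Alder–Rickert benzannulation with 1-methoxy-3-(trimethylsilyloxy)cyclohexa-1,3-diene.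
- The acetylenic ester comes from (S)-5-oxotetrahydrofuran-2-carboxylic acid (L-glutamic acid series, brings C3) via an acyl ylide and loss of Ph3P=O.
- Ring order: the benzene ring is formed first; the phthalide lactone then closes by lactone-to-lactone switch on the same oxygen; no ring is formed afterwards.

Assumption: both enantiopure lactones, the Wittig ylide, 3-methoxycyclohex-2-en-1-one and methyl 9-chloro-9-oxononanoate are bought; side-chain carbons are called C1' (on phthalide C3) to C14'.

**Step 1**
Reactants: 1 (S)-5-oxotetrahydrofuran-2-carboxylic acid; 2 methyl (triphenyl-λ5-phosphanylidene)acetate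
Product: 3 methyl 3-oxo-3-[(2S)-5-oxooxolan-2-yl]-2-(triphenyl-λ5-phosphanylidene)propanoate
Conditions: DCC, DMAP (cat.), CH2Cl2, 0 °C to rt
Reagents that add atoms: none
Why: Carbodiimide activation of the acid and C-acylation of the stabilised Wittig ylide give the β-keto phosphorane, and the stereocentre bought with 1 is not touched because the ylide-conjugated ketone is hardly enolisable.

**Step 2**
Reactants: 3 methyl 3-oxo-3-[(2S)-5-oxooxolan-2-yl]-2-(triphenyl-λ5-phosphanylidene)propanoate
Product: 4 methyl 3-[(2S)-5-oxooxolan-2-yl]prop-2-ynoate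
Conditions: flash vacuum pyrolysis, 500 °C, 0.01 mbar, cold trap
Reagents that add atoms: none
Why: Thermal intramolecular Wittig-type extrusion of Ph3P=O from the β-keto ylide (acyl ylide pyrolysis) gives the acetylenic ester under neutral gas-phase conditions, so the propargylic stereocentre is retained.

**Step 3**
Reactants: 5 3-methoxycyclohex-2-en-1-one
Product: 6 1-methoxy-3-(trimethylsilyloxy)cyclohexa-1,3-diene
Conditions: LiN(iPr)2, THF, −78 °C; then Me3SiCl, −78 °C to rt; distillation
Reagents that add atoms: chlorotrimethylsilane (C[Si](C)(C)Cl)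
Why: Kinetic α'-deprotonation of the vinylogous ester and O-silylation (silyl dienol ether formation) give the cross-conjugated diene.

**Step 4**
Reactants: 4 methyl 3-[(2S)-5-oxooxolan-2-yl]prop-2-ynoate; 6 1-methoxy-3-(trimethylsilyloxy)cyclohexa-1,3-diene
Product: 9 (S)-3-(5-hydroxy-7-methoxy-1-oxo-1,3-dihydroisobenzofuran-3-yl)propanoic acid, via bicyclo[2.2.2]octadiene cycloadduct 7 (not isolated), via aryl silyl ether methyl ester 8 (not isolated)
Conditions: 6 (2 equiv), neat, sealed tube, 160 °C; then LiOH, THF–H2O, rt; then 2 M HCl, 40 °C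
Reagents that add atoms: water (O)
Why: Alder–Rickert reaction (Diels–Alder addition of the nucleophilic diene terminus to the ynoate β-carbon, then retro-Diels–Alder loss of ethylene) builds the arene with OMe ortho and O–Si para to the ester, after which hydroxide cleaves the silyl ether and the butyrolactone and acidification closes the benzylic hydroxyl onto the aryl carboxyl to give the more stable phthalide without ever breaking the C–O bond of the stereocentre.

**Step 5**
Reactants: 10 (S)-γ-valerolactone; 11 methyl 9-chloro-9-oxononanoate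
Product: 13 (12S)-12-hydroxy-9-oxotridecanoic acid, via α-acyl lactone 12 (not isolated)
Conditions: 10 (2.1 equiv), LiN(iPr)2 (2.1 equiv), THF, −78 °C; then 11, −78 to −20 °C; then 3 M H2SO4 (aq), reflux
Reagents that add atoms: water (O)
Why: Crossed Claisen C-acylation of the lactone lithium enolate (the second equivalent of enolate serves as base) followed by acid hydrolysis and β-keto acid decarboxylation gives the γ-hydroxy ketone acid, and only acyl–oxygen bonds are cleaved, so the carbinol stereocentre bought with 10 is retained.

**Step 6**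
Reactants: 9 (S)-3-(5-hydroxy-7-methoxy-1-oxo-1,3-dihydroisobenzofuran-3-yl)propanoic acid; 13 (12S)-12-hydroxy-9-oxotridecanoic acid
Product: 15 (S)-5-hydroxy-3-[(S)-13-hydroxy-10-oxotetradecyl]-7-methoxyisobenzofuran-1(3H)-one, via N-acyloxyphthalimide ester 14 (not isolated)
Conditions: N-hydroxyphthalimide (1.0 equiv), DIC (1.0 equiv), DMA, rt; then 13 (2.5 equiv), [Ir(dF(CF3)ppy)2(dtbbpy)]PF6 (2 mol%), NiCl2·(MeOCH2CH2OMe) (10 mol%), 4,4'-di-tert-butyl-2,2'-bipyridine (12 mol%), Cs2CO3 (0.25 equiv), degassed DMA, 450 nm LEDs, 25 °C
Reagents that add atoms: none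
Why: Proposed new method: a redox-neutral, cross-selective doubly decarboxylative C(sp3)–C(sp3) coupling of a redox-active ester with a free carboxylic acid. Bipyridine-ligated zerovalent nickel adds oxidatively to 14 (single-electron transfer, loss of CO2 and phthalimide anion, radical rebound) to give a primary alkyl divalent nickel species. The excited trivalent iridium photocatalyst oxidises the carboxylate of 13 (Kolbe-type, loss of CO2) to the ω-keto primary alkyl radical, which is captured at nickel. Reductive elimination from the dialkyl trivalent nickel species forms the C2'–C3' bond, and the divalent iridium returns monovalent nickel to the zerovalent state. The phthalimide anion set free deprotonates the next molecule of 13, so only catalytic base is needed and the phenol stays protonated and unoxidised. The two alkyl groups reach nickel by two different elementary steps, which is the source of cross-selectivity. The closest known reaction types are the metallaphotoredox decarboxylative alkylation of carboxylic acids with alkyl halides and the nickel-catalysed reductive coupling of two redox-active esters. No stereocentre is formed or touched.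

**Compound list**
1 | (S)-5-oxotetrahydrofuran-2-carboxylic acid | OC(=O)[C@@H]1CCC(=O)O1 | starting material
2 | methyl (triphenyl-λ5-phosphanylidene)acetate | COC(=O)C=P(c1ccccc1)(c1ccccc1)c1ccccc1 | starting material
3 | methyl 3-oxo-3-[(2S)-5-oxooxolan-2-yl]-2-(triphenyl-λ5-phosphanylidene)propanoate | COC(=O)C(=P(c1ccccc1)(c1ccccc1)c1ccccc1)C(=O)[C@@H]1CCC(=O)O1 | intermediate
4 | methyl 3-[(2S)-5-oxooxolan-2-yl]prop-2-ynoate | COC(=O)C#C[C@@H]1CCC(=O)O1 | intermediate
5 | 3-methoxycyclohex-2-en-1-one | COC1=CC(=O)CCC1 | starting material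
6 | 1-methoxy-3-(trimethylsilyloxy)cyclohexa-1,3-diene | COC1=CC(O[Si](C)(C)C)=CCC1 | intermediate
7 | methyl 1-methoxy-3-[(2S)-5-oxooxolan-2-yl]-5-(trimethylsilyloxy)bicyclo[2.2.2]octa-2,5-diene-2-carboxylate (bridgehead isomers) | COC(=O)C1=C([C@@H]2CCC(=O)O2)C2C(O[Si](C)(C)C)=CC1(OC)CC2 | intermediate
8 | methyl 2-methoxy-6-[(2S)-5-oxooxolan-2-yl]-4-(trimethylsilyloxy)benzoate | COC(=O)c1c(OC)cc(O[Si](C)(C)C)cc1[C@@H]1CCC(=O)O1 | intermediate
9 | (S)-3-(5-hydroxy-7-methoxy-1-oxo-1,3-dihydroisobenzofuran-3-yl)propanoic acid | COc1cc(O)cc2c1C(=O)O[C@H]2CCC(=O)O | intermediate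
10 | (S)-γ-valerolactone, (5S)-5-methyloxolan-2-one | C[C@H]1CCC(=O)O1 | starting material
11 | methyl 9-chloro-9-oxononanoate | COC(=O)CCCCCCCC(Cl)=O | starting material
12 | methyl 9-[(5S)-5-methyl-2-oxooxolan-3-yl]-9-oxononanoate (epimers at the acylated carbon) | COC(=O)CCCCCCCC(=O)C1C[C@H](C)OC1=O | intermediate
13 | (12S)-12-hydroxy-9-oxotridecanoic acid | OC(=O)CCCCCCCC(=O)CC[C@H](C)O | intermediate
14 | 1,3-dioxoisoindolin-2-yl (S)-3-(5-hydroxy-7-methoxy-1-oxo-1,3-dihydroisobenzofuran-3-yl)propanoate | COc1cc(O)cc2c1C(=O)O[C@H]2CCC(=O)ON1C(=O)c2ccccc2C1=O | intermediate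
15 | (S)-5-hydroxy-3-[(S)-13-hydroxy-10-oxotetradecyl]-7-methoxyisobenzofuran-1(3H)-one | COc1cc(O)cc2c1C(=O)O[C@H]2CCCCCCCCCC(=O)CC[C@H](C)O | target

**Step count and risks**
Total step count: 6 (steps 4, 5 and 6 are one-pot, two-stage operations). Longest linear sequence: 4 (steps 1, 2, 4, 6).

The three steps most likely to fail:

Step 6 (the proposed new coupling) is the least certain. It may give homodimers and protodecarboxylation products, acyl exchange between the carboxylate of 13 and the active ester 14 could scramble the two roles, and any phenolate formed would quench the photocatalyst. The fallback uses known chemistry and sets out from 9 and 13. Acid 9 is converted to 14 as in step 6 but isolated, and 13 is esterified (N-hydroxyphthalimide, DIC, CH2Cl2) to 1,3-dioxoisoindolin-2-yl (12S)-12-hydroxy-9-oxotridecanoate F1. Then 14 and F1 (3 equiv) are joined by the established nickel-electrocatalytic reductive coupling of two redox-active esters (NiCl2·6H2O, 2,2'-bipyridine, AgNO3, Mg sacrificial anode, carbon cathode, NMP, constant current, rt). The cross-product is separated from the two homodimers, and the fallback comes back to the route at 15.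

Step 2 (pyrolytic Ph3P=O extrusion) needs special apparatus and is hard to scale, and the ylide may char before it volatilises. The fallback sets out from 1. Oxalyl chloride with catalytic DMF gives (S)-5-oxotetrahydrofuran-2-carbonyl chloride F2. Rosenmund reduction (H2, Pd/BaSO4, toluene) gives (S)-5-oxotetrahydrofuran-2-carbaldehyde F3. Ohira–Bestmann homologation (dimethyl (1-diazo-2-oxopropyl)phosphonate, K2CO3, MeOH, then TsOH to re-close any opened lactone) gives (S)-5-ethynyldihydrofuran-2(3H)-one F4. Palladium-catalysed oxidative methoxycarbonylation of the terminal alkyne (PdCl2 cat., CuCl2, NaOAc, CO, MeOH, rt) then comes back to the route at 4.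

Step 4 (Alder–Rickert cascade) needs 160 °C, the diene can polymerise, and ethylene extrusion may be incomplete. The fallback sets out from 4 and replaces the cyclic diene by the acyclic 1,1-dimethoxy-3-(trimethylsilyloxy)buta-1,3-diene F5 (toluene, 90 °C). The Diels–Alder adduct, methyl 6,6-dimethoxy-2-[(2S)-5-oxooxolan-2-yl]-4-(trimethylsilyloxy)cyclohexa-1,4-diene-1-carboxylate F6, aromatises by loss of methanol instead of ethylene. This comes back to the route at 8, which is carried through the LiOH/HCl stage of step 4 to 9.

**Further compounds**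
F1 | step 6 | 1,3-dioxoisoindolin-2-yl (12S)-12-hydroxy-9-oxotridecanoate | O=C(CCCCCCCC(=O)CC[C@H](C)O)ON1C(=O)c2ccccc2C1=O
F2 | step 2 | (S)-5-oxotetrahydrofuran-2-carbonyl chloride | O=C(Cl)[C@@H]1CCC(=O)O1
F3 | step 2 | (S)-5-oxotetrahydrofuran-2-carbaldehyde | O=C[C@@H]1CCC(=O)O1
F4 | step 2 | (S)-5-ethynyldihydrofuran-2(3H)-one | C#C[C@@H]1CCC(=O)O1
F5 | step 4 | 1,1-dimethoxy-3-(trimethylsilyloxy)buta-1,3-diene | COC(OC)=CC(=C)O[Si](C)(C)C
F6 | step 4 | methyl 6,6-dimethoxy-2-[(2S)-5-oxooxolan-2-yl]-4-(trimethylsilyloxy)cyclohexa-1,4-diene-1-carboxylate | COC(=O)C1=C([C@@H]2CCC(=O)O2)CC(O[Si](C)(C)C)=CC1(OC)OC
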